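**Assumption (one line):** The C8 carbinol centre of the furfuryl intermediate is transient, so C8 epimers converge in the electrocyclization. C12 is set by torquoselective ring closure relayed from the D-xylose-derived C7 oxygen stereocentre.

## Retrosynthesis (overview)
1. Target (18) ⇐ dehydration of chlorohydrin 17 ⇐ HCl opening of enone epoxide 16 ⇐ epoxidation of dienone 15 ⇐ β-elimination of the C7-OAc from cyclopentenone 14.
2. The only ring, the 4-hydroxy-4-alkylcyclopentenone, forms by a Piancatelli rearrangement (4π conrotatory electrocyclization of the furfuryl cation from 13). This sets the C12 tertiary carbinol.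
3. Furfuryl acetate 13 ⇐ 5-lithio-2-[(Z)-octenyl]furan (12) + the xylose-derived aldehyde 8. D-Xylose, read C1→C4, supplies C5–C8; its C4 oxygen becomes the C7 relay oxygen and is later eliminated.

## Route

**Step 1**
Reactants: 1 (D-xylose); 2 ((2-carboxyethyl)triphenylphosphonium bromide)
Product: 3 ((3Z,5S,6R,7R)-5,6,7,8-tetrahydroxyoct-3-enoic acid, i.e. chain C1–C8 with D-xylose C1 as C4)
Conditions: KOtBu (4 equiv), DMSO–THF, rt; H3O+ workup
Reagents that add atoms: none beyond 2
Why: Wittig olefination of the sugar aldehyde carbon (lactol opens in situ) adds C1–C3. The sugar stereocentres are untouched; D-xylose C2/C3 become C5/C6 (S,R) and C4 becomes C7.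

**Step 2**
Reactants: 3
Product: 4 (methyl (5S,6R,7R)-5,6,7,8-tetrahydroxyoctanoate; descriptors refer to the tetraol, the spatial arrangement is unchanged)
Conditions: H2 (1 atm), 10% Pd/C, MeOH, rt; then Amberlyst-15 (H+), MeOH, rt (one pot)
Reagents that add atoms: MeOH, CO
Why: Catalytic hydrogenation saturates C3=C4. Acid methanolysis gives the methyl ester, and excess MeOH opens any δ-lactone. No stereocentre is affected.

**Step 3**
Reactants: 4
Product: 5 (8-O-trityl ether of 4)
Conditions: TrCl, pyridine, DMAP (cat.), 50 °C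
Reagents that add atoms: trityl chloride, ClC(c1ccccc1)(c1ccccc1)c1ccccc1
Why: Bulky trityl chloride silylation-type protection is selective for the single primary hydroxyl, leaving the secondary alcohols for acetylation.

**Step 4**
Reactants: 5
Product: 6 (5,6,7-tri-O-acetyl-8-O-trityl ester)
Conditions: Ac2O, pyridine, DMAP (cat.), 0 °C→rt
Reagents that add atoms: acetic anhydride, CC(=O)OC(C)=O
Why: Acetylation of the three secondary OH groups installs the final C5/C6 acetates and the C7 leaving group.

**Step 5**
Reactants: 6
Product: 7 (methyl 5,6,7-triacetoxy-8-hydroxyoctanoate)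
Conditions: ZnBr2, CH2Cl2, rt
Reagents that add atoms: none
Why: Lewis-acid detritylation is mild and leaves the acetates and ester intact.

**Step 6**
Reactants: 7
Product: 8 (methyl (5S,6R,7S)-5,6,7-triacetoxy-8-oxooctanoate, the aldehyde)
Conditions: Dess–Martin periodinane, NaHCO3, CH2Cl2, rt
Reagents that add atoms: none
Why: Dess–Martin oxidation under buffered, non-basic conditions gives the aldehyde without β-elimination or α-epimerization. The aldehyde is used immediately.

**Step 7**
Reactants: 9 ((Z)-oct-2-en-1-ol)
Product: 10 ((Z)-1-bromooct-2-ene)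
Conditions: CBr4, PPh3, CH2Cl2, 0 °C
Reagents that add atoms: carbon tetrabromide, BrC(Br)(Br)Br
Why: Appel bromination proceeds by SN2 at the primary carbon, so the Z-alkene is retained.

**Step 8**
Reactants: 11 (furan); 10
Product: 12 (2-[(Z)-oct-2-en-1-yl]furan)
Conditions: n-BuLi, THF, −20 °C; then CuI (10 mol %), 10, −20 °C→rt
Reagents that add atoms: none beyond 10
Why: Lithiation of furan then Cu-catalysed SN2 alkylation of the allylic bromide installs the C13–C20 chain on furan C5 (the future C12).

**Step 9**
Reactants: 12; 8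
Product: 13 (furfuryl acetate: 5-[(Z)-octenyl]furan-2-yl–CH(OAc)–C7…C5 triacetate; C8 epimers)
Conditions: n-BuLi, THF, 0 °C; CeCl3, −78 °C; add 8; then Ac2O, −78→0 °C
Reagents that add atoms: acetic anhydride, CC(=O)OC(C)=O
Why: Organocerium 1,2-addition to the aldehyde is chemoselective over the esters. Quenching with Ac2O acetylates the C8 alkoxide whether or not a 1,2-acyl shift from C7 occurred, so one constitution results. The C8 centre is transient.

**Step 10 (key step)**
Reactants: 13
Product: 14 (methyl (5S,6R)-5,6-diacetoxy-7-acetoxy-cyclopentenone: trans-4-hydroxy-4-[(Z)-octenyl]-5-(triacetoxyalkyl)cyclopent-2-enone)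
Conditions: Dy(OTf)3 (5 mol %), MeCN–H2O (9:1), 60 °C
Reagents that add atoms: water, O
Why: This is a Piancatelli rearrangement. Ionization of the furfuryl acetate, water capture at furan C5 and ring opening give a hydroxypentadienyl cation, which closes by 4π conrotation to the 4-hydroxy-4-alkyl-5-substituted cyclopentenone (OH trans to the C8 side chain). The C7-OAc centre biases the sense of conrotation (forming C8–C12 bond anti to the C7–O bond), setting C12 as (R), which is the required configuration.

**Step 11**
Reactants: 14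
Product: 15 (dienone: 7E-ene, C12-OH, 5,6-diacetate)
Conditions: DBU, CH2Cl2, 0 °C, 10 min
Reagents that add atoms: none
Why: E1cB loss of the β-acetoxy group from the acidic C8–H gives the conjugated exocyclic (E)-alkylidene, the thermodynamic isomer. C8 and C7 stereochemistry is destroyed and C12, C6 and C5 are untouched.

**Step 12**
Reactants: 15
Product: 16 (C10–C11 epoxy ketone; epoxide diastereomers not defined, as both centres are lost in step 14)
Conditions: t-BuOOH, DBU (cat.), THF, 0 °C
Reagents that add atoms: tert-butyl hydroperoxide, CC(C)(C)OO (delivers O)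
Why: Weitz–Scheffer nucleophilic epoxidation selects the less substituted, more electrophilic ring enone C10=C11 over the exocyclic enone and the isolated Z-alkene.

**Step 13**
Reactants: 16
Product: 17 (10-chloro-11-hydroxy ketone)
Conditions: HCl (4 M in dioxane), Et2O, 0 °C
Reagents that add atoms: hydrogen chloride, Cl
Why: Chloride opens the α,β-epoxy ketone at the α-carbon (SN2 activated by the carbonyl), placing Cl at C10.

**Step 14**
Reactants: 17
Product: 18 (Punaglandin 4)
Conditions: MsCl, Et3N, CH2Cl2, −10→0 °C
Reagents that add atoms: none (the mesylate is lost in the elimination)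
Why: The secondary C11–OH is mesylated (the tertiary C12–OH is not), then E1cB elimination through the acidic C10–H gives the 10-chloroenone.

## Compound list
1 | D-xylose | O=C[C@H](O)[C@@H](O)[C@H](O)CO | starting material
2 | (2-carboxyethyl)triphenylphosphonium bromide | OC(=O)CC[P+](c1ccccc1)(c1ccccc1)c1ccccc1.[Br-] | starting material
3 | (3Z)-5,6,7,8-tetrahydroxyoct-3-enoic acid | OC(=O)C/C=C\[C@H](O)[C@@H](O)[C@H](O)CO | intermediate
4 | methyl 5,6,7,8-tetrahydroxyoctanoate | COC(=O)CCC[C@H](O)[C@@H](O)[C@H](O)CO | intermediate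
5 | 8-O-trityl ether of 4 | COC(=O)CCC[C@H](O)[C@@H](O)[C@H](O)COC(c1ccccc1)(c1ccccc1)c1ccccc1 | intermediate
6 | 5,6,7-triacetate of 5 | COC(=O)CCC[C@H](OC(C)=O)[C@@H](OC(C)=O)[C@H](OC(C)=O)COC(c1ccccc1)(c1ccccc1)c1ccccc1 | intermediate
7 | methyl 5,6,7-triacetoxy-8-hydroxyoctanoate | COC(=O)CCC[C@H](OC(C)=O)[C@@H](OC(C)=O)[C@H](OC(C)=O)CO | intermediate
8 | methyl 5,6,7-triacetoxy-8-oxooctanoate | COC(=O)CCC[C@H](OC(C)=O)[C@@H](OC(C)=O)[C@H](OC(C)=O)C=O | intermediate
9 | (Z)-oct-2-en-1-ol | CCCCC/C=C\CO | starting material
10 | (Z)-1-bromooct-2-ene | CCCCC/C=C\CBr | intermediate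
11 | furan | c1ccoc1 | starting material
12 | 2-[(Z)-oct-2-en-1-yl]furan | CCCCC/C=C\Cc1ccco1 | intermediate
13 | furfuryl acetate (C8 epimers) | CCCCC/C=C\Cc1ccc(o1)C(OC(C)=O)[C@@H](OC(C)=O)[C@H](OC(C)=O)[C@H](CCCC(=O)OC)OC(C)=O | intermediate
14 | trans-4-hydroxycyclopentenone | CCCCC/C=C\C[C@@]1(O)C=CC(=O)[C@H]1[C@@H](OC(C)=O)[C@H](OC(C)=O)[C@H](CCCC(=O)OC)OC(C)=O | intermediate
15 | 7E-dienone | CCCCC/C=C\C[C@@]1(O)C=CC(=O)/C1=C/[C@H](OC(C)=O)[C@H](CCCC(=O)OC)OC(C)=O | intermediate
16 | C10–C11 epoxy ketone | CCCCC/C=C\C[C@@]1(O)C2OC2C(=O)/C1=C/[C@H](OC(C)=O)[C@H](CCCC(=O)OC)OC(C)=O | intermediate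
17 | 10-chloro-11-hydroxy ketone | CCCCC/C=C\C[C@@]1(O)C(O)C(Cl)C(=O)/C1=C/[C@H](OC(C)=O)[C@H](CCCC(=O)OC)OC(C)=O | intermediate
18 | Punaglandin 4 | CCCCC/C=C\C[C@@]1(O)C=C(Cl)C(=O)/C1=C/[C@H](OC(C)=O)[C@H](CCCC(=O)OC)OC(C)=O | target

## Totals
Total steps: 14. Longest linear sequence: 12 (steps 1–6, 9–14).

## Three steps most likely to fail
1. **Step 10 (Piancatelli).** The β-acetoxy group disfavours cation formation, the C7-relayed torquoselectivity may be modest, and the acetates may hydrolyse. Fallback: run the same sequence from the C7-epimeric aldehyde made from L-arabinose (read C1→C4, which also gives 5S,6S), to reverse the relay sense.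
2. **Steps 12–14 (epoxidation, HCl opening, dehydration).** Base can cause retro-aldol or acetate loss, and the wrong enone may be epoxidized. Fallback: install chlorine before ring formation by running the Piancatelli on a 3-chlorofuran-derived furfuryl acetate, which delivers the 10-chloroenone directly.
3. **Steps 1 and 6 (free-sugar Wittig; sensitive α,β-diacetoxy aldehyde).** Possible epimerization at C2, and β-elimination of the aldehyde. Fallback: skip the aldehyde. Use the peracetylated furanose lactol and C-glycosylate 12 (TMSOTf), then open the resulting furyl C-glycoside in the Piancatelli step.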